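**Plan**

- Chain numbering: C1 is the diarylmethine on ring A, C7 is the benzylic CH2. The retrosynthesis first cuts the cinnamoyl C–C bond to ring A. It then cuts C4–C5 and C5–C6 together: C5 is a lone CH(OH) flanked only by the allylic C4H2 and the C6–C7 phenethyl arm, four bonds from C1 and outside ring A, so it can enter as a single carbon from CH2Cl2 on boron.
- Further cuts: C3–C4 (CH2 insertion into an alkenylboronate), C2=C3 (cross-metathesis) and the C1–ring A bond (allylic arylation).
- Forward: ring A is joined to a 4-oxygenated cinnamyl unit (C1–C3), C2=C3 is borylated by metathesis, C4 is inserted, C5 and the phenethyl arm are added in one pot, the C–B bond is oxidised, and the cinnamoyl group is put on ring A before global MOM removal. No ring is formed.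
- Stereochemistry: C1 (R) comes from a chiral NHC–copper catalyst in the SN2' arylation. C5 (S) comes from (R,R)-1,2-dicyclohexylethane-1,2-diol on boron, through two stereospecific 1,2-shifts and a stereoretentive oxidation. Both alkenes are E, from metathesis and from the cinnamoyl reagent.

Key step: step 10

Remark: diol 12 and amide 27 are taken as purchased reagents; each is otherwise one step from (R,R)-hydrobenzoin or cinnamoyl chloride.

**Route**

Step 1
Reactants: 1 5-methoxyresorcinol
Product: 2 1-methoxy-3,5-bis(methoxymethoxy)benzene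
Conditions: MOMCl, i-Pr2NEt, CH2Cl2, 0 °C → rt
Reagents that add atoms: chloromethyl methyl ether, COCCl
Why: O-alkylation of both phenols with the chloromethyl ether (MOM acetal formation) should be clean under amine base, and the two MOM ethers later direct lithiation to the carbon between them.

Step 2
Reactants: 3 methyl (E)-4-hydroxycinnamate
Product: 4 methyl (E)-3-[4-(methoxymethoxy)phenyl]prop-2-enoate
Conditions: MOMCl, i-Pr2NEt, CH2Cl2, 0 °C → rt
Reagents that add atoms: chloromethyl methyl ether, COCCl
Why: The same phenol O-alkylation masks the 4-hydroxy group as a base-stable acetal without touching the enoate.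

Step 3
Reactants: 4 methyl (E)-3-[4-(methoxymethoxy)phenyl]prop-2-enoate
Product: 5 (E)-3-[4-(methoxymethoxy)phenyl]prop-2-en-1-ol
Conditions: i-Bu2AlH, CH2Cl2, −78 → 0 °C
Reagents that add atoms: none
Why: Aluminium hydride 1,2-reduction of an α,β-unsaturated ester should stop at the allylic alcohol with the E-alkene and the MOM ether intact.

Step 4
Reactants: 5 (E)-3-[4-(methoxymethoxy)phenyl]prop-2-en-1-ol
Product: 7 1-[(E)-3-bromoprop-1-en-1-yl]-4-(methoxymethoxy)benzene, via mesylate 6 (not isolated)
Conditions: MsCl, Et3N, THF, −30 °C; LiBr, 0 °C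
Reagents that add atoms: lithium bromide, [Li+].[Br-]
Why: Mesylation followed by SN2 displacement with bromide makes the allylic bromide without acid, so the MOM ether and the electron-rich styrene should survive; the bromide is used at once.

Step 5
Reactants: 2 1-methoxy-3,5-bis(methoxymethoxy)benzene; 7 1-[(E)-3-bromoprop-1-en-1-yl]-4-(methoxymethoxy)benzene
Product: 10 5-methoxy-1,3-bis(methoxymethoxy)-2-{(1R)-1-[4-(methoxymethoxy)phenyl]prop-2-en-1-yl}benzene, via aryllithium 8 (not isolated), via arylmagnesium bromide 9 (not isolated)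
Conditions: n-BuLi, Et2O, 0 °C → rt; MgBr2·OEt2, 0 °C; then 7, CuCl (5 mol %), chiral C2-symmetric 1,3-bis(arylmethyl)-4,5-diphenylimidazolinium chloride (6 mol %), CH2Cl2, −78 °C
Reagents that add atoms: none
Why: Directed ortho-lithiation between the two MOM ethers and transmetalation to magnesium feed a copper-catalysed enantioselective allylic substitution (SN2' arylation of a cinnamyl bromide by an aryl Grignard reagent), in which the aryl complex of monovalent copper adds at C3 anti to bromide and the trivalent copper σ-allyl eliminates reductively to the branched product, the NHC ligand enantiomer being chosen to place the aryl group on the Re face of C3 so that C1 is R.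

Step 6
Reactants: 11 dibutyl vinylboronate; 12 (1R,2R)-1,2-dicyclohexylethane-1,2-diol
Product: 13 (4R,5R)-4,5-dicyclohexyl-2-ethenyl-1,3,2-dioxaborolane
Conditions: pentane, MgSO4, rt; volatiles removed under vacuum
Reagents that add atoms: none
Why: Transesterification of an acyclic boronic ester by a 1,2-diol is driven by chelate formation and removal of butanol.

Step 7
Reactants: 10 5-methoxy-1,3-bis(methoxymethoxy)-2-{(1R)-1-[4-(methoxymethoxy)phenyl]prop-2-en-1-yl}benzene; 13 (4R,5R)-4,5-dicyclohexyl-2-ethenyl-1,3,2-dioxaborolane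
Product: 14 (4R,5R)-4,5-dicyclohexyl-2-{(1E,3R)-3-[4-methoxy-2,6-bis(methoxymethoxy)phenyl]-3-[4-(methoxymethoxy)phenyl]prop-1-en-1-yl}-1,3,2-dioxaborolane
Conditions: RuCl2(=CHPh)(H2IMes)(PCy3) (second-generation Grubbs catalyst, 5 mol %), 1,4-benzoquinone (10 mol %), CH2Cl2, 40 °C
Reagents that add atoms: none
Why: Olefin cross-metathesis of a terminal alkene with a vinylboronic ester releases ethene and should give the E-alkenylboronate, since the boryl group and the bulky C1 substituents disfavour the Z isomer, while benzoquinone suppresses hydride-mediated double-bond migration so that C1 is untouched.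

Step 8
Reactants: 14 (4R,5R)-4,5-dicyclohexyl-2-{(1E,3R)-3-[4-methoxy-2,6-bis(methoxymethoxy)phenyl]-3-[4-(methoxymethoxy)phenyl]prop-1-en-1-yl}-1,3,2-dioxaborolane
Product: 17 (4R,5R)-4,5-dicyclohexyl-2-{(2E,4R)-4-[4-methoxy-2,6-bis(methoxymethoxy)phenyl]-4-[4-(methoxymethoxy)phenyl]but-2-en-1-yl}-1,3,2-dioxaborolane, via chloromethyllithium 15 (not isolated), via chloromethyl borate 16 (not isolated)
Conditions: ClCH2I, n-BuLi, THF, −78 °C → rt
Reagents that add atoms: chloroiodomethane, ClCI
Why: In this one-carbon boronic ester homologation, chloromethyllithium formed by fast iodine–lithium exchange in the presence of 14 adds to boron and the alkenyl group undergoes a 1,2-shift with loss of chloride and retention of the E geometry, giving the allylboronic ester before any base can reach the C1–H.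

Step 9
Reactants: 18 (2-bromoethyl)benzene
Product: 19 2-phenylethylmagnesium bromide
Conditions: Mg, I2 (cat.), THF, rt → 45 °C
Reagents that add atoms: magnesium, [Mg]
Why: Grignard formation by insertion of magnesium into a primary C–Br bond is routine, and slow addition of the bromide keeps Wurtz coupling low.

Step 10
Reactants: 17 (4R,5R)-4,5-dicyclohexyl-2-{(2E,4R)-4-[4-methoxy-2,6-bis(methoxymethoxy)phenyl]-4-[4-(methoxymethoxy)phenyl]but-2-en-1-yl}-1,3,2-dioxaborolane; 19 2-phenylethylmagnesium bromide
Product: 24 (4R,5R)-4,5-dicyclohexyl-2-{(3S,5E,7R)-7-[4-methoxy-2,6-bis(methoxymethoxy)phenyl]-7-[4-(methoxymethoxy)phenyl]-1-phenylhept-5-en-3-yl}-1,3,2-dioxaborolane, via dichloromethyllithium 20 (not isolated), via dichloromethyl borate 21 (not isolated), via α-chloro boronic ester 22 (not isolated), via phenethyl borate 23 (not isolated)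
Conditions: CH2Cl2, n-BuLi, THF, −100 °C; 17; ZnCl2 (3 equiv), −100 °C → rt; 19, −78 °C → rt
Reagents that add atoms: dichloromethane, ClCCl
Why: Dichloromethyllithium 20 adds to the trigonal boron of 17 to give borate 21, and zinc chloride then assists loss of one chloride while the allylic C4 carbon shifts from boron to carbon, which is the Matteson homologation of a chiral diol boronic ester. The C2-symmetric (R,R)-diol makes the two chlorides of 21 diastereotopic, and the one whose zinc-assisted departure keeps the migrating group clear of the nearer cyclohexyl group is lost, which for this diol is known to give the αS chloride 22; zinc chloride also binds the released chloride and so suppresses epimerisation by chloride exchange. Grignard reagent 19 then forms borate 23, and the phenethyl group migrates antiperiplanar to the C–Cl bond with inversion, fixing C5 of 24 in the arrangement that becomes the S carbinol. No ring closes; the step makes the C4–C5 and C5–C6 bonds and one stereocentre. The allyl group moves by a plain 1,2-shift without allylic transposition, so the E-alkene and C1 stay as they are, and the C1–H is not removed because the carbenoid is captured by boron at −100 °C and the Grignard reagent adds to boron faster than it deprotonates. The selectivity required is the choice between the two diastereotopic chlorides followed by clean inversion, and both are secured by the diol on boron alone, C1 being too remote to interfere.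

Step 11
Reactants: 24 (4R,5R)-4,5-dicyclohexyl-2-{(3S,5E,7R)-7-[4-methoxy-2,6-bis(methoxymethoxy)phenyl]-7-[4-(methoxymethoxy)phenyl]-1-phenylhept-5-en-3-yl}-1,3,2-dioxaborolane
Product: 25 (3S,5E,7R)-7-[4-methoxy-2,6-bis(methoxymethoxy)phenyl]-7-[4-(methoxymethoxy)phenyl]-1-phenylhept-5-en-3-ol
Conditions: H2O2 (30% aq), NaOH (2 M aq), THF, 0 °C → rt
Reagents that add atoms: hydrogen peroxide, OO
Why: Oxidation of the C–B bond by hydroperoxide proceeds by a 1,2-shift of C5 from boron to oxygen with retention, so the S configuration should be kept, and neither the alkene nor the MOM ethers react.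

Step 12
Reactants: 25 (3S,5E,7R)-7-[4-methoxy-2,6-bis(methoxymethoxy)phenyl]-7-[4-(methoxymethoxy)phenyl]-1-phenylhept-5-en-3-ol
Product: 26 (3S,5E,7R)-7-[3-bromo-4-methoxy-2,6-bis(methoxymethoxy)phenyl]-7-[4-(methoxymethoxy)phenyl]-1-phenylhept-5-en-3-ol
Conditions: NBS (1.0 equiv), MeCN, −20 °C, dark
Reagents that add atoms: N-bromosuccinimide, O=C1CCC(=O)N1Br
Why: Electrophilic aromatic bromination should occur on ring A, which carries three alkoxy groups and whose two free positions are equivalent by rotation about the C1–aryl bond, much faster than on the mono-alkoxy ring or the alkene.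

Step 13
Reactants: 26 (3S,5E,7R)-7-[3-bromo-4-methoxy-2,6-bis(methoxymethoxy)phenyl]-7-[4-(methoxymethoxy)phenyl]-1-phenylhept-5-en-3-ol; 27 (E)-N-methoxy-N-methylcinnamamide
Product: 30 (E)-1-{3-[(1R,2E,5S)-5-hydroxy-1-[4-(methoxymethoxy)phenyl]-7-phenylhept-2-en-1-yl]-6-methoxy-2,4-bis(methoxymethoxy)phenyl}-3-phenylprop-2-en-1-one, via dilithio species 28 (not isolated), via lithium hemiaminal 29 (not isolated)
Conditions: n-BuLi (2.1 equiv), THF, −78 °C; 27, −78 → 0 °C; aq NH4Cl
Reagents that add atoms: none
Why: After deprotonation of the hydroxyl group, bromine–lithium exchange at −78 °C is far faster than removal of the C1–H, and acylation of the aryllithium by the Weinreb amide stops at the chelated tetrahedral adduct 29, so the enone appears only on work-up and neither over-addition nor conjugate addition should follow.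

Step 14
Reactants: 30 (E)-1-{3-[(1R,2E,5S)-5-hydroxy-1-[4-(methoxymethoxy)phenyl]-7-phenylhept-2-en-1-yl]-6-methoxy-2,4-bis(methoxymethoxy)phenyl}-3-phenylprop-2-en-1-one
Product: 31 (E)-1-{2,4-dihydroxy-3-[(1R,2E,5S)-5-hydroxy-1-(4-hydroxyphenyl)-7-phenylhept-2-en-1-yl]-6-methoxyphenyl}-3-phenylprop-2-en-1-one
Conditions: HCl (3 M aq), MeOH, 40 °C
Reagents that add atoms: none
Why: Acid-catalysed acetal cleavage (transacetalisation to methanol) removes the three aryl MOM groups under conditions mild enough that the acylated ring A should not ionise at C1, and the homoallylic alcohol and both E-alkenes are left alone.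

**Compound list**

1 | 5-methoxyresorcinol | COc1cc(O)cc(O)c1 | starting material
2 | 1-methoxy-3,5-bis(methoxymethoxy)benzene | COCOc1cc(OC)cc(OCOC)c1 | intermediate
3 | methyl (E)-4-hydroxycinnamate | COC(=O)/C=C/c1ccc(O)cc1 | starting material
4 | methyl (E)-3-[4-(methoxymethoxy)phenyl]prop-2-enoate | COCOc1ccc(/C=C/C(=O)OC)cc1 | intermediate
5 | (E)-3-[4-(methoxymethoxy)phenyl]prop-2-en-1-ol | COCOc1ccc(/C=C/CO)cc1 | intermediate
6 | (E)-3-[4-(methoxymethoxy)phenyl]prop-2-en-1-yl methanesulfonate (formed in the flask) | COCOc1ccc(/C=C/COS(C)(=O)=O)cc1 | intermediate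
7 | 1-[(E)-3-bromoprop-1-en-1-yl]-4-(methoxymethoxy)benzene | COCOc1ccc(/C=C/CBr)cc1 | intermediate
8 | [4-methoxy-2,6-bis(methoxymethoxy)phenyl]lithium (formed in the flask) | COCOc1cc(OC)cc(OCOC)c1[Li] | intermediate
9 | [4-methoxy-2,6-bis(methoxymethoxy)phenyl]magnesium bromide (formed in the flask) | COCOc1cc(OC)cc(OCOC)c1[Mg]Br | intermediate
10 | 5-methoxy-1,3-bis(methoxymethoxy)-2-{(1R)-1-[4-(methoxymethoxy)phenyl]prop-2-en-1-yl}benzene | COc1cc(OCOC)c([C@H](C=C)c2ccc(OCOC)cc2)c(OCOC)c1 | intermediate
11 | dibutyl vinylboronate | C=CB(OCCCC)OCCCC | starting material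
12 | (1R,2R)-1,2-dicyclohexylethane-1,2-diol | O[C@H](C1CCCCC1)[C@@H](C1CCCCC1)O | starting material
13 | (4R,5R)-4,5-dicyclohexyl-2-ethenyl-1,3,2-dioxaborolane | C=CB1O[C@H](C2CCCCC2)[C@@H](C2CCCCC2)O1 | intermediate
14 | (4R,5R)-4,5-dicyclohexyl-2-{(1E,3R)-3-[4-methoxy-2,6-bis(methoxymethoxy)phenyl]-3-[4-(methoxymethoxy)phenyl]prop-1-en-1-yl}-1,3,2-dioxaborolane | COc1cc(OCOC)c([C@H](/C=C/B2O[C@H](C3CCCCC3)[C@@H](C3CCCCC3)O2)c2ccc(OCOC)cc2)c(OCOC)c1 | intermediate
15 | chloromethyllithium (formed in the flask) | [Li]CCl | intermediate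
16 | lithium chloromethyl borate of 14, boron carrying CH2Cl and the alkenyl group (formed in the flask) | [Li+].COc1cc(OCOC)c([C@H](/C=C/[B-]2(CCl)O[C@H](C3CCCCC3)[C@@H](C3CCCCC3)O2)c2ccc(OCOC)cc2)c(OCOC)c1 | intermediate
17 | (4R,5R)-4,5-dicyclohexyl-2-{(2E,4R)-4-[4-methoxy-2,6-bis(methoxymethoxy)phenyl]-4-[4-(methoxymethoxy)phenyl]but-2-en-1-yl}-1,3,2-dioxaborolane | COc1cc(OCOC)c([C@H](/C=C/CB2O[C@H](C3CCCCC3)[C@@H](C3CCCCC3)O2)c2ccc(OCOC)cc2)c(OCOC)c1 | intermediate
18 | (2-bromoethyl)benzene | BrCCc1ccccc1 | starting material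
19 | 2-phenylethylmagnesium bromide | Br[Mg]CCc1ccccc1 | intermediate
20 | dichloromethyllithium (formed in the flask) | [Li]C(Cl)Cl | intermediate
21 | lithium dichloromethyl borate of 17, boron carrying CHCl2 and the allyl group (formed in the flask) | [Li+].COc1cc(OCOC)c([C@H](/C=C/C[B-]2(C(Cl)Cl)O[C@H](C3CCCCC3)[C@@H](C3CCCCC3)O2)c2ccc(OCOC)cc2)c(OCOC)c1 | intermediate
22 | (4R,5R)-2-{(1S,3E,5R)-1-chloro-5-[4-methoxy-2,6-bis(methoxymethoxy)phenyl]-5-[4-(methoxymethoxy)phenyl]pent-3-en-1-yl}-4,5-dicyclohexyl-1,3,2-dioxaborolane (formed in the flask) | COc1cc(OCOC)c([C@H](/C=C/C[C@@H](Cl)B2O[C@H](C3CCCCC3)[C@@H](C3CCCCC3)O2)c2ccc(OCOC)cc2)c(OCOC)c1 | intermediate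
23 | bromomagnesium borate from 22 and 19, boron carrying the phenethyl group and the (S)-α-chloroalkyl group (formed in the flask) | Br[Mg+].COc1cc(OCOC)c([C@H](/C=C/C[C@@H](Cl)[B-]2(CCc3ccccc3)O[C@H](C3CCCCC3)[C@@H](C3CCCCC3)O2)c2ccc(OCOC)cc2)c(OCOC)c1 | intermediate
24 | (4R,5R)-4,5-dicyclohexyl-2-{(3S,5E,7R)-7-[4-methoxy-2,6-bis(methoxymethoxy)phenyl]-7-[4-(methoxymethoxy)phenyl]-1-phenylhept-5-en-3-yl}-1,3,2-dioxaborolane | COc1cc(OCOC)c([C@H](/C=C/C[C@@H](B2O[C@H](C3CCCCC3)[C@@H](C3CCCCC3)O2)CCc2ccccc2)c2ccc(OCOC)cc2)c(OCOC)c1 | intermediate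
25 | (3S,5E,7R)-7-[4-methoxy-2,6-bis(methoxymethoxy)phenyl]-7-[4-(methoxymethoxy)phenyl]-1-phenylhept-5-en-3-ol | COc1cc(OCOC)c([C@H](/C=C/C[C@@H](O)CCc2ccccc2)c2ccc(OCOC)cc2)c(OCOC)c1 | intermediate
26 | (3S,5E,7R)-7-[3-bromo-4-methoxy-2,6-bis(methoxymethoxy)phenyl]-7-[4-(methoxymethoxy)phenyl]-1-phenylhept-5-en-3-ol | COc1cc(OCOC)c([C@H](/C=C/C[C@@H](O)CCc2ccccc2)c2ccc(OCOC)cc2)c(OCOC)c1Br | intermediate
27 | (E)-N-methoxy-N-methylcinnamamide | CON(C)C(=O)/C=C/c1ccccc1 | starting material
28 | lithium alkoxide of 26 with lithium in place of bromine on ring A (formed in the flask) | COc1cc(OCOC)c([C@H](/C=C/C[C@@H](O[Li])CCc2ccccc2)c2ccc(OCOC)cc2)c(OCOC)c1[Li] | intermediate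
29 | dilithium salt of the tetrahedral N-methoxy-N-methyl hemiaminal from 28 and 27, new carbon not controlled (formed in the flask) | COc1cc(OCOC)c([C@H](/C=C/C[C@@H](O[Li])CCc2ccccc2)c2ccc(OCOC)cc2)c(OCOC)c1C(O[Li])(N(C)OC)/C=C/c1ccccc1 | intermediate
30 | (E)-1-{3-[(1R,2E,5S)-5-hydroxy-1-[4-(methoxymethoxy)phenyl]-7-phenylhept-2-en-1-yl]-6-methoxy-2,4-bis(methoxymethoxy)phenyl}-3-phenylprop-2-en-1-one | COc1cc(OCOC)c([C@H](/C=C/C[C@@H](O)CCc2ccccc2)c2ccc(OCOC)cc2)c(OCOC)c1C(=O)/C=C/c1ccccc1 | intermediate
31 | (E)-1-{2,4-dihydroxy-3-[(1R,2E,5S)-5-hydroxy-1-(4-hydroxyphenyl)-7-phenylhept-2-en-1-yl]-6-methoxyphenyl}-3-phenylprop-2-en-1-one | COc1cc(O)c([C@H](/C=C/C[C@@H](O)CCc2ccccc2)c2ccc(O)cc2)c(O)c1C(=O)/C=C/c1ccccc1 | target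

**Step count**

Total: 14 steps. Longest linear sequence: 11 steps (from 3 through steps 2, 3, 4, 5, 7, 8, 10, 11, 12, 13, 14).

**Steps most likely to fail**

Step 5. Transfer of a doubly ortho-substituted aryl group from copper may give poor enantiofacial discrimination and leakage to the linear substitution product. The fallback sets C1 by 1,3-chirality transfer instead of catalyst control.
- Purchased (E)-4-(4-hydroxyphenyl)but-3-en-2-one would be protected (MOMCl, i-Pr2NEt) to (E)-4-[4-(methoxymethoxy)phenyl]but-3-en-2-one F1.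
- F1 would be reduced with BH3·SMe2 and (R)-2-methyl-CBS-oxazaborolidine to (S,E)-4-[4-(methoxymethoxy)phenyl]but-3-en-2-ol F2.
- F2 would be esterified with picolinic acid (DCC, DMAP) to (S,E)-4-[4-(methoxymethoxy)phenyl]but-3-en-2-yl picolinate F3.
- Grignard reagent 9, made from 2 as in step 5, with CuBr·SMe2 in THF should displace the magnesium-chelated picolinate in an anti SN2' sense. With the methyl group turned away from the alkene this should give 5-methoxy-1,3-bis(methoxymethoxy)-2-{(1R,2E)-1-[4-(methoxymethoxy)phenyl]but-2-en-1-yl}benzene F4.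
- The propenyl group of F4 would undergo the cross-metathesis of step 7 with 13, losing propene.
- The fallback sets out from 2 and comes back to the route at 14.

Step 10. Chloride exchange at the α-chloro boronic ester before the Grignard reagent has reacted may erode diastereocontrol; the second migration may stall in the presence of zinc salts; and the Lewis acid may attack the aryl MOM ethers. The fallback replaces auxiliary control by a reagent-controlled lithiation–borylation in which the diol on boron is a spectator.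
- 3-Phenylpropan-1-ol would be esterified with 2,4,6-triisopropylbenzoyl chloride to 3-phenylpropyl 2,4,6-triisopropylbenzoate F5.
- Deprotonation with s-BuLi and (+)-sparteine in Et2O at −78 °C should give (R)-1-lithio-3-phenylpropyl 2,4,6-triisopropylbenzoate F6.
- F6 would be borylated by 17 with retention to the lithium borate F7.
- On warming, the allyl group of F7 should migrate with inversion and loss of the benzoate, giving 24 without Lewis acid; C5–C6 is then already present in the carbenoid and only C4–C5 is formed.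
- The fallback sets out from 17 and comes back at 24.

Step 7. Productive metathesis at the hindered allylic position may be slow, and ruthenium hydride double-bond migration into conjugation with both aryl rings would destroy C1. The fallback brings in C4 with a more reactive partner, so no boron 1,2-shift is needed for the C3–C4 bond.
- Allylboronic acid, from allylmagnesium bromide and B(OMe)3 with acidic work-up, would be esterified with 12 to (4R,5R)-2-allyl-4,5-dicyclohexyl-1,3,2-dioxaborolane F8, a type one olefin.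
- Cross-metathesis of F8 with 10 under the same ruthenium catalyst at lower temperature should give 17 directly with loss of ethene; the bulky C1 substituents favour the E isomer, and step 8 is omitted.
- The fallback sets out from 10 and comes back at 17.

**Further compounds**

F1 | step 5 | (E)-4-[4-(methoxymethoxy)phenyl]but-3-en-2-one | CC(=O)/C=C/c1ccc(OCOC)cc1
F2 | step 5 | (S,E)-4-[4-(methoxymethoxy)phenyl]but-3-en-2-ol | C[C@H](O)/C=C/c1ccc(OCOC)cc1
F3 | step 5 | (S,E)-4-[4-(methoxymethoxy)phenyl]but-3-en-2-yl pyridine-2-carboxylate | C[C@H](OC(=O)c1ccccn1)/C=C/c1ccc(OCOC)cc1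
F4 | step 5 | 5-methoxy-1,3-bis(methoxymethoxy)-2-{(1R,2E)-1-[4-(methoxymethoxy)phenyl]but-2-en-1-yl}benzene | COc1cc(OCOC)c([C@H](/C=C/C)c2ccc(OCOC)cc2)c(OCOC)c1
F5 | step 10 | 3-phenylpropyl 2,4,6-triisopropylbenzoate | CC(C)c1cc(C(C)C)c(C(=O)OCCCc2ccccc2)c(C(C)C)c1
F6 | step 10 | (R)-1-lithio-3-phenylpropyl 2,4,6-triisopropylbenzoate | [Li][C@@H](OC(=O)c1c(C(C)C)cc(C(C)C)cc1C(C)C)CCc1ccccc1
F7 | step 10 | lithium borate from F6 and 17 | [Li+].COc1cc(OCOC)c([C@H](/C=C/C[B-]2([C@@H](OC(=O)c3c(C(C)C)cc(C(C)C)cc3C(C)C)CCc3ccccc3)O[C@H](C3CCCCC3)[C@@H](C3CCCCC3)O2)c2ccc(OCOC)cc2)c(OCOC)c1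
F8 | step 7 | (4R,5R)-2-allyl-4,5-dicyclohexyl-1,3,2-dioxaborolane | C=CCB1O[C@H](C2CCCCC2)[C@@H](C2CCCCC2)O1
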